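Remark (one assumption on notation): every intermediate carries the eudesmane/germacrane numbering of the target (carvone C5 = C1, C6 = C10, C1 = C5, C2 = C4, C3 = C3, C4 = C2; the acetate arm supplies C9 and C8, the allyl ether C6 and C7, methyl acrylate C11 and C12, the iminium salt C13). β is the face that carries the C10 methyl group, α the opposite face.

## The problem

The target is a germacranolide. Its ten-membered carbocycle (C1–C10) carries an E trisubstituted alkene at C1=C10, a trans 4,5-epoxide, acetates at C2 and C6, and an α-methylene-γ-lactone fused trans across C7–C8. Six stereocentres (C2, C4, C5, C6, C7, C8) and one alkene geometry must be fixed, and a mobile medium ring gives little substrate control. One relation can be trusted on the ring itself: a free C6 hydroxyl can deliver an oxidant to C4=C5 from the peripheral face, so C6 can set C4 and C5. C2, C6, C7 and C8 therefore have to be in place before the ring exists. Closing a ten-membered ring by bond formation costs entropy and transannular strain and leaves two E trisubstituted alkenes to be made elsewhere. The fragile elements are the 1(10),4-diene of any precursor (Cope rearrangement on heating, acid-induced transannular cyclisation), the α-methylene lactone (conjugate acceptor), the epoxy alcohol (Payne migration) and the two acetates, so the endgame must be late and mild. The enabling feature is that C1=C10 and the C4=C5 alkene behind the epoxide flank the transannular C5–C10 axis. The ring is a trans-decalin with its ring-fusion bond cut, so a donor on C4 and a leaving group on C1 of such a decalin can open it to the diene.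

## Retrosynthesis

**34 back to 31** (acetate C–O bonds, silyl ether, the two epoxide C–O bonds). In allylic alcohol 31 the C6–H bond eclipses C4=C5 to avoid the cis C4 methyl, which puts the hydroxyl on the peripheral face. A vanadium-bound peroxide is delivered there and should give 32 with the 4R,5R configuration. The C1=C10 alkene sits next to a silylated oxygen and is not directed. Desilylation gives 33 and acetylation 34; the acetates come last so that no ester is exposed to a carbanion step. The forward steps ask for a chemoselective directed epoxidation and two orthogonal ethers (PMB on O6, TBS on O2).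

**31 back to 27** (O6–PMB, C11=C13). The methylene is added after the ring exists (27 to 30), because an α-methylene lactone would not survive alkoxide, hydride or a copper boryl species. Oxidative debenzylation of 30 gives 31. Compound 27 is one carbon simpler and carries only robust ethers.

**27 back to 25** (C4=C5 and C1=C10 become C4–B and C1–OMs; the C5–C10 bond is restored). Unlike ring closure at C5–C6, C6–C7 or C3–C4, this cut needs no macrocyclisation, and the chair geometry fixes both alkenes as E. Compound 25 is a rigid trans-decalin with O2, O6, C11 and O8 all equatorial. The forward step needs boron equatorial on C4, H5 trans to the C10 methyl and an equatorial sulfonate on C1.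

**25 back to 20** (C1–OMs, O2–Si, C2–H, C4–B). Boron is placed by conjugate borylation, which needs a carbonyl two atoms from C4. The carbonyl is put at C2 (enone 20) and not at C6. With C2=O the acceptor alkene C3=C4 is trisubstituted, as in 3-methylcyclohexenone, and C5 and C6 are already set. Conjugation through C6 would make the alkene tetrasubstituted and would leave the C6 carbinol to a hydride reduction from a face blocked by two axial methyl groups. The same shielding applies to C2 in 21, so 21 is reduced under equilibrating conditions to the equatorial alcohol 22. Compounds 23, 24 and 25 follow by moving the silyl group from O1 to O2 and mesylating O1.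

**20 back to 17** (C2=O, lactone C–O, C7–C8). Enone 20 comes from alkene 19 by oxidation of the only ring methylene next to C3=C4. Ring B of 19 is opened at C7–C8: a C8 ketyl adding to a C7 enoate (17 to 18 to 19) makes the bond, the C8 carbinol and the C7 centre at once through a chair with all ring B substituents equatorial. The neighbouring aldol cuts would leave a C6 or C8 ketone whose hydride reduction gives the axial alcohol. Compound 17 is monocyclic with C1, C5, C6 and C10 set.

**17 back to 13** (C7=C11, O6–PMB, C5–C6). Aldehyde 17 is unmasked from 16, and enoate 16 comes from vinyl ether 15 by cross-metathesis. The C5–C6 bond is traced to allyl ether 13 through carbinol 14. The [2,3] shift carries carbon from the 3β oxygen to the β face of C5, creates the C6 carbinol and leaves the alkene at C3=C4 where the borylation needs it. A glycolate Claisen shift would make the same bond, but through the boat it must adopt beside the quaternary C10 it would give the opposite C6 configuration.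

**13 back to 8** (O-allyl, O-TES, ester reduction, inversion at C3, transposition). Compounds 13, 12 and 11 are adjustments of acetate 10, the Mitsunobu inversion product of allylic alcohol 9. Alcohol 9 is the Wharton product of epoxy ketone 8. The inversion is needed because nucleophilic epoxidation occurs anti to the C1 substituent, whereas the shift to C5 must start from the face of the C1 oxygen.

**8 back to 1** (O–Si, O–Ac, C1–O, epoxide, C10–C9, C10–C14). Compound 8 comes from 7 and 6. Acetate 6 arises from 4 by ozonolysis and Criegee rearrangement through 5, which turns the isopropenyl group into the C1 oxygen with retention. Compound 4 is the epoxide of 3, and 3 comes from (R)-carvone 1 through 2 by two α-alkylations. The second electrophile enters anti to the isopropenyl group, so the methyl ends cis to the future C1 oxygen. Carvone supplies ring A, the C4 methyl, the C1 stereocentre and the enone that is relayed through C3 into the C5–C6 bond.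

## Roads not taken

Alternative 1: The cut is C5–C6. CrCl2 with catalytic NiCl2 would turn the alkenyl iodide of iodo aldehyde A2 into an alkenylchromium species that adds to the C6 aldehyde, closing the ring to A1.
- Merits: the fragments are convergent, the C6 hydroxyl appears where the directed epoxidation needs it, and lactone, methylene and C2 acetate are already present. The endgame is two steps and the whole route is probably shorter than the chosen one, which is a real advantage.
- Weak points: it is a ten-membered ring closure needing high dilution. The C6 configuration is set only by the adjacent C7 centre in a flexible transition state. Both E alkenes and the C2 centre must be built separately in open-chain chemistry.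
- Comparison: the chosen plan sets against this a ring formation that cannot fail for entropic reasons, alkene geometry fixed by a chair, and four stereocentres set on a rigid decalin. It pays with a long linear sequence.

Alternative 2: The cut is C6–C7. n-BuLi would deprotonate C6 of the 13-membered diallylic ether A4, and a [2,3] shift onto C7 would contract the ring to A3.
- Merits: one step forms C6–C7, the C6 hydroxyl and the C11=C13 methylene. The 13-membered ether is easier to close than a ten-membered carbocycle. In bond economy this step is better than anything in the chosen plan.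
- Weak points: C6 and C13 are both allylic α-oxy positions, so the lithiation site is uncertain. The [1,2] shift competes. The relative configuration at C6 and C7, and its relation to C8, depends on a transannular transition state that is hard to predict. C12 still has to be oxidised and lactonised among three silyl ethers.
- Comparison: the chosen plan has no step of such density, but each of its stereocentres is set by a ring-controlled reaction of predictable sense.

Alternative 3: The cut is C3–C4. BF3·OEt2 would promote attack of C3 of the silyl dienol ether in A6 on its C4 methyl ketone to give A5, whose chlorohydrin would later close to the epoxide.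
- Merits: the C4 oxygen and the epoxide precursor come without any alkene epoxidation. The enone fixes the C1=C10 geometry. No protecting-group exchange is needed at C6.
- Weak points: an aldol onto a ketone in a medium ring is reversible. Facial control at C4 rests on the α-chloro centre alone. The Lewis acid meets an α-methylene lactone. The C2 ketone must afterwards be reduced selectively on the flexible ring, and the trans epoxide requires the correct C4/C5 relation.
- Comparison: this road avoids the redox detour at C2 that the chosen plan accepts. The chosen plan sets C2 on a decalin and takes C4/C5 from a directed epoxidation.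

Key step: step 22

## Route

Step 1
Reactants: 1 (R)-carvone
Product: 2 (5R,6S)-2,6-dimethyl-5-(prop-1-en-2-yl)cyclohex-2-en-1-one (trans-6-methylcarvone)
Conditions: LiN(i-Pr)2, THF, −78 °C; MeI, −78 to 0 °C
Reagents that add atoms: iodomethane, CI
Why: Kinetic enolate alkylation at the only α-CH2, anti to the isopropenyl group; this centre becomes trigonal again in step 2, so only the constitution matters.

Step 2
Reactants: 2 trans-6-methylcarvone
Product: 3 methyl 2-[(1S,6S)-1,3-dimethyl-2-oxo-6-(prop-1-en-2-yl)cyclohex-3-en-1-yl]acetate (C10 quaternary; methyl cis and acetate arm trans to the C1 isopropenyl group)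
Conditions: LiN(i-Pr)2, THF, −78 °C; BrCH2CO2Me, −78 to −20 °C
Reagents that add atoms: methyl bromoacetate, COC(=O)CBr
Why: Second enolate alkylation with a reactive α-halo ester; the electrophile again enters anti to the isopropenyl group, which leaves the methyl cis to it and so sets the C1/C10 relation of the whole series.

Step 3
Reactants: 3 ring A keto ester
Product: 4 3α,4α-epoxy ketone of 3 (epoxide oxygen trans to the C1 isopropenyl group)
Conditions: H2O2 (30% aq.), NaOH (cat.), MeOH, 0 °C
Reagents that add atoms: hydrogen peroxide, OO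
Why: Weitz–Scheffer nucleophilic epoxidation; hydroperoxide should add axially to C3 anti to the equatorial C1 substituent, as in carvone itself, and the isolated isopropenyl alkene is inert.

Step 4
Reactants: 4 isopropenyl epoxy ketone
Product: 6 1β-acetoxy-3α,4α-epoxy ketone (isopropenyl replaced by acetoxy), via methoxy hydroperoxide 5 (not isolated)
Conditions: O3, CH2Cl2/MeOH, −78 °C; then Ac2O, Et3N, DMAP (cat.), 0 to 23 °C
Reagents that add atoms: ozone, [O-][O+]=O; methanol, CO
Why: Ozonolysis of the only alkene in methanol gives the α-methoxy hydroperoxide; its acetylation triggers a Criegee rearrangement in which the secondary ring carbon C1 migrates to oxygen with retention, so the C1 oxygen is β.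

Step 5
Reactants: 6 1β-acetate
Product: 7 1β-hydroxy-3α,4α-epoxy ketone
Conditions: K2CO3 (cat.), MeOH, 0 °C
Reagents that add atoms: none
Why: Mild transesterification; low temperature and catalytic carbonate should avoid retro-aldol cleavage of the β-hydroxy ketone, and the methyl ester is inert by degeneracy.

Step 6
Reactants: 7 1β-alcohol
Product: 8 1β-(tert-butyldimethylsilyloxy)-3α,4α-epoxy ketone
Conditions: TBSOTf, 2,6-lutidine, CH2Cl2, −78 to 0 °C
Reagents that add atoms: tert-butyldimethylsilyl trifluoromethanesulfonate, CC(C)(C)[Si](C)(C)OS(=O)(=O)C(F)(F)F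
Why: Silylation of a hindered neopentyl-type alcohol needs the silyl triflate; the silyl ether survives hydrazine, hydride and alkyllithium in the next steps.

Step 7
Reactants: 8 epoxy ketone
Product: 9 allylic alcohol (1β-OTBS; 3α-OH; C4=C5; C10 methyl and CH2CO2Me)
Conditions: N2H4·H2O, AcOH (cat.), MeOH, 0 to 23 °C
Reagents that add atoms: none
Why: Wharton transposition: the epoxide oxygen stays on C3 with its α configuration and the alkene appears at C4=C5 with loss of N2; condensation at the hindered carbonyl is the slow event.

Step 8
Reactants: 9 3α-allylic alcohol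
Product: 10 3β-acetate (inverted at C3)
Conditions: PPh3, DIAD, AcOH, THF, 0 °C
Reagents that add atoms: acetic acid, CC(=O)O
Why: Mitsunobu inversion; SN2 at C3 should prevail because the SN2′ terminus C5 lies next to the quaternary C10, and the 3β oxygen is what the later suprafacial shift to the β face of C5 requires.

Step 9
Reactants: 10 3β-acetate methyl ester
Product: 11 diol (3β-OH; C10 arm reduced to CH2CH2OH; 1β-OTBS)
Conditions: LiAlH4, THF, 0 °C
Reagents that add atoms: none
Why: One hydride reagent cleaves the allylic acetate and reduces the methyl ester to the C8 primary alcohol; the silyl ether and the alkene are inert.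

Step 10
Reactants: 11 diol
Product: 12 8-O-triethylsilyl ether (3β-OH free)
Conditions: TESCl, imidazole, CH2Cl2, −40 °C
Reagents that add atoms: chlorotriethylsilane, CC[Si](Cl)(CC)CC
Why: Selective silylation of the primary over the hindered secondary allylic hydroxyl.

Step 11
Reactants: 12 3β-alcohol
Product: 13 3β-O-allyl ether
Conditions: NaH, allyl bromide, Bu4NI (cat.), THF/DMF, 0 to 23 °C
Reagents that add atoms: allyl bromide, C=CCBr
Why: Williamson etherification; no base-sensitive group remains.

Step 12
Reactants: 13 allyl ether
Product: 15 (6S)-6-(4-methoxybenzyloxy) compound (C5β–CH(OPMB)–CH=CH2; 5α-H; C3=C4; 1β-OTBS; 8-OTES), via C6 alcohol 14 (not isolated)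
Conditions: n-BuLi, THF, −78 to −30 °C; then PMBBr, DMPU, −30 to 23 °C
Reagents that add atoms: 4-methoxybenzyl bromide, COc1ccc(CBr)cc1
Why: [2,3]-Wittig rearrangement of a cis-carveol-type ether: lithiation at the allyl CH2, then a suprafacial shift from the 3β oxygen to the β face of C5, forms C5–C6 and moves the alkene to C3=C4; in the envelope transition state the vinyl group should lie exo, away from ring A and the C10 substituents, which gives the 6S carbinol (6α oxygen of the later decalin); the lithium alkoxide is benzylated in the same flask.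

Step 13
Reactants: 15 vinyl PMB ether
Product: 16 methyl (E)-enoate (C6–CH=CH–CO2Me)
Conditions: methyl acrylate, second-generation Hoveyda–Grubbs catalyst (cat.), CH2Cl2, 40 °C
Reagents that add atoms: methyl acrylate, C=CC(=O)OC
Why: Cross-metathesis of a terminal alkene with an acrylate is E-selective; the trisubstituted ring alkene does not take part.

Step 14
Reactants: 16 primary TES ether
Product: 17 C8 aldehyde (C10 arm CH2CHO)
Conditions: (COCl)2, DMSO, CH2Cl2, −78 °C; Et3N, −78 to −20 °C
Reagents that add atoms: none
Why: Swern conditions convert a primary triethylsilyl ether directly into the aldehyde while the secondary TBS ether, the PMB ether and the enoate stay intact.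

Step 15
Reactants: 17 aldehyde enoate
Product: 19 1β-TBSO-6α-PMBO-13-nor-5α-eudesm-3-en-8α,12-olide, via hydroxy ester 18 (not isolated)
Conditions: SmI2, t-BuOH, THF, −78 to 0 °C; then p-TsOH·H2O (cat.), CH2Cl2, 23 °C
Reagents that add atoms: none
Why: Ketyl–olefin radical cyclisation (6-exo-trig) of the C8 ketyl onto C7 of the enoate closes ring B; a chair with the C6 ether, the ester arm and the samarium alkoxide equatorial, the alkoxide turned away from the axial C10 methyl, should give the trans-decalin with 7β-CH2CO2Me and 8α-OH, which lactonise under acid.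

Step 16
Reactants: 19 Δ3-alkene
Product: 20 2-oxo-3-ene (ring A enone; 1β-OTBS)
Conditions: CrO3, 3,5-dimethylpyrazole, CH2Cl2, −20 °C
Reagents that add atoms: chromium trioxide, O=[Cr](=O)=O
Why: Allylic oxidation of the only ring methylene flanking C3=C4 gives the enone; the other ring allylic position (C5) is a shielded methine, and the low temperature is chosen to spare the PMB ether.

Step 17
Reactants: 20 enone
Product: 21 4α-(4,4,5,5-tetramethyl-1,3,2-dioxaborolan-2-yl)-4β-methyl-2-oxo compound
Conditions: CuCl (cat.), NaOt-Bu (cat.), DPEphos (cat.), B2pin2, MeOH, THF, 23 °C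
Reagents that add atoms: bis(pinacolato)diboron, CC1(C)OB(OC1(C)C)B1OC(C)(C)C(C)(C)O1
Why: Copper-catalysed conjugate borylation of a β-methyl cyclohexenone; the copper boryl should add to the α face because the axial C10 methyl, 1,3 to C4, shields the β face, giving the equatorial 4α boronate with the methyl axial; methanol protonates the enolate at C3.

Step 18
Reactants: 21 β-boryl ketone
Product: 22 2α-alcohol (1β-OTBS)
Conditions: Al(Oi-Pr)3, i-PrOH, acetone (trace), toluene, 80 °C
Reagents that add atoms: none
Why: Meerwein–Ponndorf–Verley reduction under reversible conditions; the kinetically formed axial 2β-alcohol suffers two syn-axial methyl groups and is re-oxidised, so the mixture should drain into the equatorial 2α-alcohol, which a simple hydride attacking from the open α face would not give.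

Step 19
Reactants: 22 1β-silyl ether
Product: 23 1β,2α-diol
Conditions: TBAF, AcOH, THF, 0 to 23 °C
Reagents that add atoms: none
Why: Buffered fluoride removes the C1 silyl group; the tertiary alkyl pinacol boronate binds fluoride reversibly and should survive at this temperature.

Step 20
Reactants: 23 diol
Product: 24 2α-TBS ether (1β-OH free)
Conditions: TBSCl, imidazole, DMF, 0 °C
Reagents that add atoms: tert-butyldimethylsilyl chloride, CC(C)(C)[Si](C)(C)Cl
Why: The C2 hydroxyl is the less hindered one; the C1 hydroxyl is flanked by the quaternary C10, so silylation should be selective.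

Step 21
Reactants: 24 1β-alcohol
Product: 25 1β-methanesulfonate (2α-OTBS; 4α-Bpin; 6α-OPMB; 8α,12-olide)
Conditions: MsCl, Et3N, CH2Cl2, −20 to 0 °C
Reagents that add atoms: methanesulfonyl chloride, CS(=O)(=O)Cl
Why: Sulfene-mediated mesylation works on hindered secondary alcohols; the equatorial sulfonate cannot undergo anti elimination and is stable until the boron is activated.

Step 22
Reactants: 25 boronate mesylate
Product: 27 (1(10)E,4E)-(2S,6R,7R,8S)-2-(tert-butyldimethylsilyloxy)-6-(4-methoxybenzyloxy)-13-norgermacra-1(10),4-dien-8,12-olide, via boronate complex 26 (not isolated)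
Conditions: KOt-Bu, THF, 0 to 23 °C
Reagents that add atoms: none
Why: tert-Butoxide adds to boron to give the tetracoordinate boronate 26, whose C4–B electron pair forms C4=C5 as the C5–C10 bond breaks and its pair forms C10=C1 with loss of mesylate, a concerted Grob-type 1,4-fragmentation. The closest known reaction type is the boronate fragmentation of γ-sulfonyloxy organoboron ate complexes of trans-decalins to (E,E)-cyclodeca-1,5-dienes, here started from a pinacol ester and an alkoxide in place of a borane and hydroxide. No ring is closed by bond formation: the ten-membered ring appears when the shared C5–C10 bond is cut, so no cyclisation mode or dilution is at issue. No stereocentre is created; C2, C6, C7 and C8 are carried over and C1, C4, C5 and C10 become trigonal. Both geometries follow from the chair: the equatorial C4–B bond, C5–C10 and the equatorial C1–O bond are mutually antiperiplanar, C3 is anti to C6 across C4–C5 and C9 is anti to C2 across C10–C1, so both alkenes must be E. Fragmentation has to beat elimination, substitution at C1 and attack on the lactone; the equatorial mesylate has no antiperiplanar hydrogen, C1 is neopentyl, the bulky base is a poor acyl acceptor partner, and release of the methyl/methyl 1,3-diaxial and boronate/ether peri strain drives the opening. The mixture is kept at or below room temperature and worked up at neutral pH so that the 1(10),4-diene neither rearranges by a Cope path nor cyclises across the ring.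

Step 23
Reactants: 27 germacradienolide
Product: 30 11(13)-methylene lactone (germacra-1(10),4,11(13)-trien-8,12-olide; 2-OTBS; 6-OPMB), via Mannich base 28 (not isolated), via ammonium iodide 29 (not isolated)
Conditions: LiN(i-Pr)2, THF, −78 °C; CH2=NMe2+ I−, −78 to 0 °C; MeI, MeOH, 23 °C; NaHCO3, CH2Cl2/H2O, 23 °C
Reagents that add atoms: N,N-dimethylmethyleneiminium iodide, C=[N+](C)C.[I-]
Why: Lactone enolate aminomethylation with Eschenmoser's salt, quaternisation and mild elimination give the exocyclic methylene; C7 carries no acidic hydrogen under these conditions and all operations stay at or below room temperature.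

Step 24
Reactants: 30 PMB ether
Product: 31 6-alcohol (2-OTBS)
Conditions: DDQ, CH2Cl2/pH 7 buffer, 0 °C
Reagents that add atoms: none
Why: Oxidative cleavage of the electron-rich benzyl ether under buffered conditions frees only O6; the silyl ether, the diene and the lactone are untouched.

Step 25
Reactants: 31 allylic alcohol
Product: 32 (4R,5R)-4,5-epoxy-6-ol (2-OTBS)
Conditions: VO(acac)2 (cat.), t-BuOOH, CH2Cl2, 0 °C
Reagents that add atoms: tert-butyl hydroperoxide, CC(C)(C)OO
Why: Hydroxyl-directed epoxidation: with C6–H eclipsing the alkene to avoid the cis C4 methyl, the vanadium alkoxide delivers oxygen to the peripheral face of C4=C5 only, which is the 4R,5R epoxide; the C1=C10 alkene (no free hydroxyl) and the electron-poor methylene are not touched.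

Step 26
Reactants: 32 silyl ether
Product: 33 2,6-diol
Conditions: TBAF, AcOH, THF, 0 °C
Reagents that add atoms: none
Why: Fluoride buffered with acetic acid removes the allylic silyl ether without base-induced Payne migration of the epoxy alcohol or addition to the methylene lactone.

Step 27
Reactants: 33 diol
Product: 34 target, (1(10)E)-(2S,4R,5R,6S,7R,8S)-2,6-diacetoxy-4,5-epoxygermacra-1(10),11(13)-dien-8,12-olide
Conditions: Ac2O, pyridine, DMAP (cat.), CH2Cl2, 0 °C
Reagents that add atoms: acetic anhydride, CC(=O)OC(C)=O
Why: Standard acylation of two secondary alcohols under mild base; no stereocentre is affected.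

## Compound list

1 | (R)-carvone, (5R)-2-methyl-5-(prop-1-en-2-yl)cyclohex-2-en-1-one | CC1=CC[C@H](CC1=O)C(C)=C | starting material
2 | (5R,6S)-2,6-dimethyl-5-(prop-1-en-2-yl)cyclohex-2-en-1-one | CC1=CC[C@@H](C(C)=C)[C@H](C)C1=O | intermediate
3 | methyl 2-[(1S,6S)-1,3-dimethyl-2-oxo-6-(prop-1-en-2-yl)cyclohex-3-en-1-yl]acetate | CC1=CC[C@@H](C(C)=C)[C@](C)(CC(=O)OC)C1=O | intermediate
4 | 3α,4α-epoxy ketone of 3 (1β-isopropenyl) | C[C@@]12O[C@@H]1C[C@@H](C(C)=C)[C@](C)(CC(=O)OC)C2=O | intermediate
5 | α-methoxy hydroperoxide at the former isopropenyl carbon (both epimers at that carbon) | C[C@@]12O[C@@H]1C[C@@H](C(C)(OC)OO)[C@](C)(CC(=O)OC)C2=O | intermediate (not isolated)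
6 | 1β-acetoxy-3α,4α-epoxy ketone | C[C@@]12O[C@@H]1C[C@@H](OC(C)=O)[C@](C)(CC(=O)OC)C2=O | intermediate
7 | 1β-hydroxy-3α,4α-epoxy ketone | C[C@@]12O[C@@H]1C[C@@H](O)[C@](C)(CC(=O)OC)C2=O | intermediate
8 | 1β-TBS ether of 7 | C[C@@]12O[C@@H]1C[C@@H](O[Si](C)(C)C(C)(C)C)[C@](C)(CC(=O)OC)C2=O | intermediate
9 | 3α-hydroxy-4-ene, 1β-OTBS, methyl ester arm on C10 | CC1=C[C@@](C)(CC(=O)OC)[C@H](O[Si](C)(C)C(C)(C)C)C[C@H]1O | intermediate
10 | 3β-acetate (C3 inverted) | CC1=C[C@@](C)(CC(=O)OC)[C@H](O[Si](C)(C)C(C)(C)C)C[C@@H]1OC(C)=O | intermediate
11 | 3β,8-diol (C10 arm CH2CH2OH) | CC1=C[C@@](C)(CCO)[C@H](O[Si](C)(C)C(C)(C)C)C[C@@H]1O | intermediate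
12 | 8-O-TES ether, 3β-ol | CC1=C[C@@](C)(CCO[Si](CC)(CC)CC)[C@H](O[Si](C)(C)C(C)(C)C)C[C@@H]1O | intermediate
13 | 3β-O-allyl ether | CC1=C[C@@](C)(CCO[Si](CC)(CC)CC)[C@H](O[Si](C)(C)C(C)(C)C)C[C@@H]1OCC=C | intermediate
14 | (6S)-carbinol from the [2,3] shift (C5β–CH(OH)CH=CH2, 5α-H, C3=C4) | CC1=CC[C@@H](O[Si](C)(C)C(C)(C)C)[C@](C)(CCO[Si](CC)(CC)CC)[C@H]1[C@@H](O)C=C | intermediate (not isolated)
15 | PMB ether of 14 | CC1=CC[C@@H](O[Si](C)(C)C(C)(C)C)[C@](C)(CCO[Si](CC)(CC)CC)[C@H]1[C@@H](OCc2ccc(OC)cc2)C=C | intermediate
16 | methyl (E)-enoate | CC1=CC[C@@H](O[Si](C)(C)C(C)(C)C)[C@](C)(CCO[Si](CC)(CC)CC)[C@H]1[C@@H](OCc2ccc(OC)cc2)/C=C/C(=O)OC | intermediate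
17 | C8 aldehyde of 16 | CC1=CC[C@@H](O[Si](C)(C)C(C)(C)C)[C@](C)(CC=O)[C@H]1[C@@H](OCc2ccc(OC)cc2)/C=C/C(=O)OC | intermediate
18 | 8α-hydroxy-7β-(methoxycarbonylmethyl) trans-decalin (1β-OTBS, 6α-OPMB, Δ3) | CC1=CC[C@@H](O[Si](C)(C)C(C)(C)C)[C@]2(C)C[C@H](O)[C@@H](CC(=O)OC)[C@H](OCc3ccc(OC)cc3)[C@@H]12 | intermediate (not isolated)
19 | 1β-TBSO-6α-PMBO-13-nor-5α-eudesm-3-en-8α,12-olide | CC1=CC[C@@H](O[Si](C)(C)C(C)(C)C)[C@]2(C)C[C@@H]3OC(=O)C[C@H]3[C@H](OCc4ccc(OC)cc4)[C@@H]12 | intermediate
20 | 2-oxo-3-ene of 19 | CC1=CC(=O)[C@@H](O[Si](C)(C)C(C)(C)C)[C@]2(C)C[C@@H]3OC(=O)C[C@H]3[C@H](OCc4ccc(OC)cc4)[C@@H]12 | intermediate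
21 | 4α-Bpin-4β-methyl-2-oxo compound | C[C@@]1(B2OC(C)(C)C(C)(C)O2)CC(=O)[C@@H](O[Si](C)(C)C(C)(C)C)[C@]3(C)C[C@@H]4OC(=O)C[C@H]4[C@H](OCc5ccc(OC)cc5)[C@@H]13 | intermediate
22 | 2α-alcohol, 1β-OTBS | C[C@@]1(B2OC(C)(C)C(C)(C)O2)C[C@H](O)[C@@H](O[Si](C)(C)C(C)(C)C)[C@]3(C)C[C@@H]4OC(=O)C[C@H]4[C@H](OCc5ccc(OC)cc5)[C@@H]13 | intermediate
23 | 1β,2α-diol | C[C@@]1(B2OC(C)(C)C(C)(C)O2)C[C@H](O)[C@@H](O)[C@]3(C)C[C@@H]4OC(=O)C[C@H]4[C@H](OCc5ccc(OC)cc5)[C@@H]13 | intermediate
24 | 2α-TBS ether, 1β-ol | C[C@@]1(B2OC(C)(C)C(C)(C)O2)C[C@H](O[Si](C)(C)C(C)(C)C)[C@@H](O)[C@]3(C)C[C@@H]4OC(=O)C[C@H]4[C@H](OCc5ccc(OC)cc5)[C@@H]13 | intermediate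
25 | 1β-mesylate (4α-Bpin, 2α-OTBS, 6α-OPMB, 8α,12-olide, 5α-H, 10β-Me) | C[C@@]1(B2OC(C)(C)C(C)(C)O2)C[C@H](O[Si](C)(C)C(C)(C)C)[C@@H](OS(C)(=O)=O)[C@]3(C)C[C@@H]4OC(=O)C[C@H]4[C@H](OCc5ccc(OC)cc5)[C@@H]13 | intermediate
26 | potassium tert-butoxy boronate complex of 25 | C[C@@]1([B-]2(OC(C)(C)C)OC(C)(C)C(C)(C)O2)C[C@H](O[Si](C)(C)C(C)(C)C)[C@@H](OS(C)(=O)=O)[C@]3(C)C[C@@H]4OC(=O)C[C@H]4[C@H](OCc5ccc(OC)cc5)[C@@H]13.[K+] | intermediate (not isolated)
27 | (1(10)E,4E)-(2S,6R,7R,8S)-2-TBSO-6-PMBO-13-norgermacra-1(10),4-dien-8,12-olide | [C@H]1(OC(=O)C3)C/C(C)=C/[C@@H](O[Si](C)(C)C(C)(C)C)C/C(C)=C/[C@@H](OCc2ccc(OC)cc2)[C@@H]13 | intermediate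
28 | 11-(dimethylaminomethyl) lactone (both C11 epimers) | [C@H]1(OC(=O)C3CN(C)C)C/C(C)=C/[C@@H](O[Si](C)(C)C(C)(C)C)C/C(C)=C/[C@@H](OCc2ccc(OC)cc2)[C@@H]13 | intermediate (not isolated)
29 | trimethylammonium iodide of 28 | [C@H]1(OC(=O)C3C[N+](C)(C)C)C/C(C)=C/[C@@H](O[Si](C)(C)C(C)(C)C)C/C(C)=C/[C@@H](OCc2ccc(OC)cc2)[C@@H]13.[I-] | intermediate (not isolated)
30 | (2S,6R,7R,8S)-2-TBSO-6-PMBO-germacra-1(10),4,11(13)-trien-8,12-olide | [C@H]1(OC(=O)C3=C)C/C(C)=C/[C@@H](O[Si](C)(C)C(C)(C)C)C/C(C)=C/[C@@H](OCc2ccc(OC)cc2)[C@@H]13 | intermediate
31 | 6-hydroxy-2-TBSO-germacra-1(10),4,11(13)-trien-8,12-olide | [C@H]1(OC(=O)C3=C)C/C(C)=C/[C@@H](O[Si](C)(C)C(C)(C)C)C/C(C)=C/[C@@H](O)[C@@H]13 | intermediate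
32 | (2S,4R,5R,6S,7S,8S)-4,5-epoxy-6-hydroxy-2-TBSO-germacra-1(10),11(13)-dien-8,12-olide | C=C1C(=O)O[C@H]2C/C(C)=C/[C@@H](O[Si](C)(C)C(C)(C)C)C[C@@]3(C)O[C@@H]3[C@@H](O)[C@H]12 | intermediate
33 | 4,5-epoxy-2,6-dihydroxy-germacra-1(10),11(13)-dien-8,12-olide | C=C1C(=O)O[C@H]2C/C(C)=C/[C@@H](O)C[C@@]3(C)O[C@@H]3[C@@H](O)[C@H]12 | intermediate
34 | (1(10)E)-(2S,4R,5R,6S,7R,8S)-2,6-diacetoxy-4,5-epoxygermacra-1(10),11(13)-dien-8,12-olide | C=C1C(=O)O[C@H]2C/C(C)=C/[C@@H](OC(C)=O)C[C@@]3(C)O[C@@H]3[C@@H](OC(C)=O)[C@H]12 | target

## Step count and least certain steps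

Total: 27 steps. The route is fully linear from (R)-carvone, so the longest linear sequence is also 27 steps.

Step 22 (key step). The ate complex may form slowly at the hindered tertiary pinacol boronate. tert-Butoxide would then enolise or open the lactone, or the product diene would be lost by transannular reaction during a long reaction time. The fallback sets out from 25. The pinacol ester is cleaved oxidatively (NaIO4, NH4OAc, aqueous acetone) to the free boronic acid F1. Its unhindered, more Lewis-acidic boron takes up tert-butoxide or carbonate at once and fragments through the same aligned bonds, returning to the route at 27.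

Step 18. Equilibration may be incomplete, leaving the kinetically formed axial alcohol, and the hot aluminium alkoxide may open the lactone. The fallback sets out from 21. NaBH4 gives the axial 2β-alcohol F2, which is epimerised at room temperature by reversible hydrogen transfer with Ru(CO)2Cl(C5Ph5) and KOt-Bu. The thermodynamic pull is the same but the conditions are far milder; the route is rejoined at 22.

Step 17. The copper boryl may add sluggishly next to the ring-fusion carbon, or with imperfect facial selectivity if the ring A half-chair exposes the β face. The fallback goes from 20 directly to 21 with a different boron nucleophile: a metal-free, carbene-activated diboron (N-heterocyclic carbene, B2pin2, DBU, MeOH), or CuCl with a chiral bisphosphine matched to the α face so that the reagent, not the substrate, decides. This fallback forms no new compound (F0).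

Step 16. The chromium reagent may oxidise the benzylic position of the PMB ether or abstract the C5 hydrogen, giving ring-fusion oxidation products. The fallback sets out from 19 and avoids C–H oxidation.
- mCPBA gives the α-epoxide F3.
- PhSeNa (from (PhSe)2 and NaBH4) opens it at the secondary C3 to the hydroxy selenide F4.
- H2O2 causes selenoxide elimination away from the carbinol to the tertiary allylic alcohol F5.
- Pyridinium chlorochromate (C5H5NH[CrO3Cl]) effects oxidative 1,3-transposition and returns to 20.

Step 12. Lithiation may occur at the ring C3–H instead of the allyl CH2, a [1,2] shift may compete, the exo preference at C6 may erode, or the alkoxide may be benzylated incompletely. The fallback sets out from 12.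
- KH and Bu3SnCH2I give the stannylmethyl ether F6.
- Tin–lithium exchange with n-BuLi (Still–Wittig variant) gives regiospecifically the primary alcohol F7.
- Dess–Martin periodinane gives the aldehyde F8.
- CH2=CHMgBr adds under Felkin–Anh control to give 14, which is benzylated (NaH, PMBCl) to rejoin the route at 15.

Step 15. The aldehyde may be reduced without cyclisation, pinacol coupling may intervene, the allylic PMB-oxy group may be lost reductively from the enoate, or the C7/C8 relation may come out wrong. The fallback sets out from 17. An intramolecular Stetter reaction with a triazolium-derived carbene gives the C8 ketone F9, whose C7 centre is epimerisable to the equatorial arrangement. Equilibrating reduction with Al(Oi-Pr)3 in i-PrOH then gives 18, which lactonises to 19.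

## Further compounds

F1 | step 22 | boronic acid corresponding to 25 (4α-B(OH)2) | C[C@@]1(B(O)O)C[C@H](O[Si](C)(C)C(C)(C)C)[C@@H](OS(C)(=O)=O)[C@]3(C)C[C@@H]4OC(=O)C[C@H]4[C@H](OCc5ccc(OC)cc5)[C@@H]13
F2 | step 18 | axial 2β-alcohol, C2 epimer of 22 | C[C@@]1(B2OC(C)(C)C(C)(C)O2)C[C@@H](O)[C@@H](O[Si](C)(C)C(C)(C)C)[C@]3(C)C[C@@H]4OC(=O)C[C@H]4[C@H](OCc5ccc(OC)cc5)[C@@H]13
F0 | step 17 | none | none
F3 | step 16 | 3α,4α-epoxide of 19 | C[C@@]12O[C@@H]1C[C@@H](O[Si](C)(C)C(C)(C)C)[C@]3(C)C[C@@H]4OC(=O)C[C@H]4[C@H](OCc5ccc(OC)cc5)[C@@H]23
F4 | step 16 | 3β-phenylselanyl-4α-hydroxy compound | C[C@@]1(O)[C@@H]([Se]c6ccccc6)C[C@@H](O[Si](C)(C)C(C)(C)C)[C@]3(C)C[C@@H]4OC(=O)C[C@H]4[C@H](OCc5ccc(OC)cc5)[C@@H]13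
F5 | step 16 | 4α-hydroxy-4β-methyl-2-ene (tertiary allylic alcohol) | C[C@@]1(O)C=C[C@@H](O[Si](C)(C)C(C)(C)C)[C@]3(C)C[C@@H]4OC(=O)C[C@H]4[C@H](OCc5ccc(OC)cc5)[C@@H]13
F6 | step 12 | 3β-O-(tributylstannylmethyl) ether of 12 | CC1=C[C@@](C)(CCO[Si](CC)(CC)CC)[C@H](O[Si](C)(C)C(C)(C)C)C[C@@H]1OC[Sn](CCCC)(CCCC)CCCC
F7 | step 12 | C5β-hydroxymethyl compound (C6 primary alcohol, C3=C4) | CC1=CC[C@@H](O[Si](C)(C)C(C)(C)C)[C@](C)(CCO[Si](CC)(CC)CC)[C@H]1CO
F8 | step 12 | C6 aldehyde | CC1=CC[C@@H](O[Si](C)(C)C(C)(C)C)[C@](C)(CCO[Si](CC)(CC)CC)[C@H]1C=O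
F9 | step 15 | 8-oxo-7β-(methoxycarbonylmethyl) trans-decalin | CC1=CC[C@@H](O[Si](C)(C)C(C)(C)C)[C@]2(C)CC(=O)[C@@H](CC(=O)OC)[C@H](OCc3ccc(OC)cc3)[C@@H]12
A1 | alternative 1 | 6-hydroxy-2-acetoxy-germacra-1(10),4,11(13)-trien-8,12-olide | [C@H]1(OC(=O)C3=C)C/C(C)=C/[C@@H](OC(C)=O)C/C(C)=C/[C@@H](O)[C@@H]13
A2 | alternative 1 | open-chain (E)-alkenyl iodide with the C6 aldehyde on the lactone | O=C[C@@H]1C(=C)C(=O)O[C@H]1C/C(C)=C/[C@@H](OC(C)=O)C/C(C)=C/I
A3 | alternative 2 | germacra-1(10),4,11(13)-trien-6-ol with C2, C8 and C12 silyl ethers | [C@H]1(O[Si](C)(C)C(C)(C)C)C/C(C)=C/[C@@H](O[Si](C)(C)C(C)(C)C)C/C(C)=C/[C@@H](O)[C@@H]1C(=C)CO[Si](C)(C)C(C)(C)C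
A4 | alternative 2 | 13-membered diallylic ether (C6–O–C13, C7=C11) | [C@H]1(O[Si](C)(C)C(C)(C)C)C/C(C)=C/[C@@H](O[Si](C)(C)C(C)(C)C)C/C(C)=C/COC/C(CO[Si](C)(C)C(C)(C)C)=C/1
A5 | alternative 3 | ten-membered C2 enone chlorohydrin | [C@H]1(OC(=O)C3=C)C/C(C)=C/C(=O)C[C@@](C)(O)[C@@H](Cl)[C@@H](O[Si](C)(C)C(C)(C)C)[C@@H]13
A6 | alternative 3 | open-chain silyl dienol ether with the α-chloro methyl ketone | C=C(O[Si](C)(C)C)/C=C(C)/C[C@@H]1OC(=O)C(=C)[C@H]1[C@H](O[Si](C)(C)C(C)(C)C)[C@H](Cl)C(C)=O
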